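The ratio of Xb to Xa in the green charge is 21.7%. Each Xp takes one Xa and one Xb, so Xb is the limiting reagent, and this ratio is the ceiling on Xp as a share of the Xa charged.

| flask | Xa | Xb | Xc | time |
|---|---|---|---|---|
| grey | 50.0 mM | 50.0 mM | 5.00 mM |  |
| teal | 30.0 mM | 30.0 mM | 5.00 mM |  |
| ochre | 100 mM | 50.0 mM | 5.00 mM |  |
| violet | 50.0 mM | 50.0 mM | 2.50 mM |  |
| green | 230 mM | 50.0 mM | 5.00 mM | 4.4 h |

| run | time / h | [Xp] / mM |
|---|---|---|
| grey run | 0.18 | 0.3 |
| grey run | 0.34 | 0.8 |
| grey run | 0.64 | 2.0 |
| grey run | 1.2 | 4.8 |
| grey run | 2.3 | 11.2 |
| grey run | 4.4 | 22.3 |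
| teal run | 0.18 | 0.4 |
| teal run | 0.34 | 0 |
| teal run | 0.64 | 0.5 |
| teal run | 1.2 | 1.6 |
| teal run | 2.3 | 4.6 |
| teal run | 4.4 | 8.2 |
| ochre run | 0.18 | 0.6 |
| ochre run | 0.34 | 2.2 |
| ochre run | 0.64 | 4.8 |
| ochre run | 1.2 | 11.0 |
| ochre run | 2.3 | 24.9 |
| ochre run | 4.4 | 41.0 |
| violet run | 0.18 | 0.7 |
| violet run | 0.34 | 0.5 |
| violet run | 0.64 | 1.3 |
| violet run | 1.2 | 3.8 |
| violet run | 2.3 | 8.6 |
| violet run | 4.4 | 18.3 |

(standard deviation of a reading: 0.3 mM)

- order of the initial rate in [Xa], near the charge of the grey run, the rate being that where two percent of its Xa are Xp (one fixed amount of Xp, the same in the runs compared)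
- order of the initial rate in [Xb], near the charge of the grey run, the rate being that where two percent of its Xa are Xp
- the teal run starts with 20.0 mM less of Xa and of Xb than the grey run, and with no Xp. Compared where both hold the same amount of Xa, once fifteen percent of what the teal run was charged with has turned into Xp, is the teal run faster, slower or alike (within a tenth)?
- Xp in the green run at 4.4 h, as a share of the Xa charged

- Overall: Xa + Xb -> Xp, with Xc as catalyst.
- Constant volume, constant temperature.
- An order is taken over about fifteen percent of the charge, up and down.

The question is whether the green run gets near that ceiling by 4.4 h. I suppose that the rate is a strength times Xa times Xb. Integrated for unequal charges, this makes the logarithm of Xa over Xb climb in a straight line, at strength times the excess of Xa over Xb. The ochre run holds 41.0 mM Xp at 4.4 h, which gives a strength of 5.40 L mol⁻¹ h⁻¹, averaged over that time with the slow start counted in.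

My one number is the count, for the green run 4.27: strength times excess times time, the number of e-foldings by which Xa over Xb has grown. On this reckoning the green run has 0.547 mM of Xb left at that time, and Xp stands at 21.5%.

Is one number enough? With equal charges the closed form is the growth of one over Xb, and the strength reads 2.85 L mol⁻¹ h⁻¹ in the teal run and 3.66 L mol⁻¹ h⁻¹ in the grey run. So the strength read in the teal run is lower than in the grey run, and the teal run has also made less Xp by then, and from these two readings I expect the teal run to be the slower at equal Xa. The teal strength gives a count of 2.26 and a green share of 19.9%, but the ochre run was charged with more Xa than the other earlier runs, so its charge stands nearer the green one and I commit to 21.5%.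

The forecast gives orders of 1 and 0.5, slower for the teal run, and 21%, warning: “Saturation in Xa is the risk”.

The flask gives orders of 0.75 and 0.75, and 21.7% in the green run, against my 21.5% from a count of 4.27 and a ceiling of 21.7%.

    2 L ⇌ Xc2, settled at all times (4490 L mol⁻¹)
    L + Xa + Xb → Xp + L (3391 L² mol⁻² h⁻¹)
    Xa + Xb + Xp → 2 Xp (155.2 L² mol⁻² h⁻¹)
    Xc → L (1.213 h⁻¹)

That count rests on a strength that does not stay constant. At equal Xa, and so equal Xb, a constant strength makes the teal and grey runs alike, yet the teal run is slower, at 0.49 of the grey rate. The reason is the reaction of Xa + Xb + Xp to 2 Xp, which gains with the Xp present; with that reaction taken away, the ratio is 0.99.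

The readings are simulated from invented constants; noise was put on by code.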